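**Plan**

1. Locants: bicycle O1, C2, C3, C3a, C4, C5, C6, C7, C7a (dihydrofuran ring O1–C2–C3–C3a–C7a fused along C3a=C7a to the six-membered ring C3a–C4–C5–C6–C7–C7a); side chain C1'–C11' on C2 (carbinols C2', C5', C6').
2. Cuts, in retrosynthetic order: C3a–C4 (C-acylation of an enol ether), C3a=C7a (Wittig olefination of an ester carbonyl), O1–C7a (ester), C3–C3a (epoxide opening by Ph3P=CH2), C2'–C3' (Grignard addition).
3. Enabling feature: C7a, the alkoxy carbon of the vinylogous ester O1–C7a=C3a–C4=O, is an ester carbon in disguise. O1–C7a is therefore made first as an ordinary ester between the C2 carbinol and the distal carboxyl of a (2R)-2-silyloxyglutarate, which fixes O1 on C7a and the C5 carbinol next to C4 before any ring exists.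
4. Forward: tail (C3'–C11') and oxirane ketone (C3, C2, C2', C1') are joined, Ph3P=CH2 adds C3a, the C2 oxygen is esterified, then the dihydrofuran ring closes (C3a=C7a), then the six-membered ring (C3a–C4), then desilylation.
5. Stereocentres: C5 from D-glutamic acid (retentive diazotisation), C5' from (R)-α-hydroxy-γ-butyrolactone, C6' and C2' from Cram chelate Grignard additions, C2 from a Sharpless kinetic resolution.

Key step: step 16

Abbreviations: TBS = tert-butyldimethylsilyl, TES = triethylsilyl; TBSO and TESO denote the silyl ethers.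

Step 1
Reactants: 1 D-glutamic acid 5-benzyl ester [(2R)-2-amino-5-(benzyloxy)-5-oxopentanoic acid]
Product: 2 (2R)-5-(benzyloxy)-2-hydroxy-5-oxopentanoic acid
Conditions: NaNO2, 1 M aq. H2SO4, 0 °C → rt
Reagents that add atoms: water, O
Why: Diazotisation and hydroxy-de-amination of an α-amino acid, which is known to run with net retention because the neighbouring carboxylate takes part (double inversion), so the (R) centre that becomes C5 is carried over from the chiral pool while the benzyl ester survives the cold dilute acid.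

Step 2
Reactants: 2 (2R)-5-(benzyloxy)-2-hydroxy-5-oxopentanoic acid
Product: 3 5-benzyl 1-methyl (2R)-2-hydroxypentanedioate
Conditions: Me3SiCHN2, MeOH/toluene, 0 °C
Reagents that add atoms: (trimethylsilyl)diazomethane, C[Si](C)(C)C=[N+]=[N-]
Why: Methyl ester formation with (trimethylsilyl)diazomethane is fast and neutral, methylates only the carboxylic acid and leaves the secondary hydroxyl, the benzyl ester and the stereocentre alone.

Step 3
Reactants: 3 5-benzyl 1-methyl (2R)-2-hydroxypentanedioate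
Product: 4 5-benzyl 1-methyl (2R)-2-(TBSO)pentanedioate
Conditions: TBSCl, imidazole, DMF, rt
Reagents that add atoms: tert-butyldimethylsilyl chloride, CC(C)(C)[Si](C)(C)Cl
Why: Standard silyl ether formation masks the C5 hydroxyl, which stops γ-lactonisation onto the benzyl ester and later acyl transfer.

Step 4
Reactants: 4 5-benzyl 1-methyl (2R)-2-(TBSO)pentanedioate
Product: 5 (4R)-4-(TBSO)-5-methoxy-5-oxopentanoic acid
Conditions: H2 (1 atm), 10% Pd/C, EtOAc, rt
Reagents that add atoms: none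
Why: Hydrogenolysis of the benzyl ester frees only the distal carboxyl (the future C7a), since the methyl ester and the TBS ether are inert to H2 over Pd/C.

Step 5
Reactants: 6 (3R)-3-hydroxyoxolan-2-one [(R)-α-hydroxy-γ-butyrolactone]; 7 5-bromo-2-methylpent-2-ene
Product: 9 (3R)-2-(4-methylpent-3-en-1-yl)oxolane-2,3-diol (lactol; both C2 epimers), via 4-methylpent-3-enyllithium 8 (not isolated)
Conditions: 7, Li (2 equiv per 7), Et2O, −10 °C; then 6 (0.45 equiv), THF, −78 °C; then H2O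
Reagents that add atoms: none
Why: Addition of an alkyllithium to a lactone at −78 °C stops at the lactol because the tetrahedral lithium alkoxide does not collapse in the cold (the first equivalent only deprotonates the hydroxyl), which gives a masked α-hydroxy ketone with the (R) carbinol of the chiral pool untouched.

Step 6
Reactants: 9 (3R)-2-(4-methylpent-3-en-1-yl)oxolane-2,3-diol
Product: 10 (3R,4S)-4,8-dimethylnon-7-ene-1,3,4-triol
Conditions: MeMgBr (4 equiv), Et2O/THF, −78 → 0 °C; then aq. NH4Cl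
Reagents that add atoms: methylmagnesium bromide, C[Mg]Br
Why: Grignard addition to the open-chain α-hydroxy ketone under Cram chelate control: magnesium ties the α-alkoxide to the carbonyl oxygen in a five-membered ring and methyl enters from the side of the α-hydrogen, which should set the tertiary carbinol as (4S) next to the (3R) centre.

Step 7
Reactants: 10 (3R,4S)-4,8-dimethylnon-7-ene-1,3,4-triol
Product: 11 (3R,4S)-4,8-dimethyl-1,3,4-tris(TESO)non-7-ene
Conditions: TESOTf (3.6 equiv), 2,6-lutidine, CH2Cl2, −78 → 0 °C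
Reagents that add atoms: triethylsilyl trifluoromethanesulfonate, CC[Si](CC)(CC)OS(=O)(=O)C(F)(F)F
Why: The silyl triflate with 2,6-lutidine silylates all three hydroxyls, the tertiary one included, so that the 1,2-diol is masked by fluoride-labile groups.

Step 8
Reactants: 11 (3R,4S)-4,8-dimethyl-1,3,4-tris(TESO)non-7-ene
Product: 12 (3R,4S)-4,8-dimethyl-3,4-bis(TESO)non-7-en-1-ol
Conditions: pyridinium p-toluenesulfonate (catalytic), MeOH/CH2Cl2, −10 °C
Reagents that add atoms: none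
Why: Acid-catalysed methanolysis cleaves a primary TES ether far faster than the hindered secondary and tertiary ones, which uncovers only the terminal hydroxyl.

Step 9
Reactants: 12 (3R,4S)-4,8-dimethyl-3,4-bis(TESO)non-7-en-1-ol
Product: 13 (3R,4S)-1-bromo-4,8-dimethyl-3,4-bis(TESO)non-7-ene
Conditions: CBr4, PPh3, 2,6-lutidine (buffer), CH2Cl2, 0 °C
Reagents that add atoms: tetrabromomethane, BrC(Br)(Br)Br
Why: Appel bromination turns the primary alcohol into the bromide by SN2 displacement of the alkoxyphosphonium ion, and the silylated tertiary oxygen cannot close a tetrahydrofuran.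

Step 10
Reactants: 14 rac-but-3-en-2-ol
Product: 15 (1R)-1-[(2S)-oxiran-2-yl]ethan-1-ol
Conditions: Ti(OiPr)4 (catalytic), D-(−)-diisopropyl tartrate, t-BuOOH (0.55 equiv), 4 Å molecular sieves, CH2Cl2, −20 °C
Reagents that add atoms: tert-butyl hydroperoxide, CC(C)(C)OO
Why: Sharpless kinetic resolution of a secondary allylic alcohol: with the D-(−)-tartrate catalyst the (R)-alcohol is epoxidised fast and erythro-selectively on the face that gives the (2S)-oxirane carbon, while the (S)-alcohol is left behind.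

Step 11
Reactants: 15 (1R)-1-[(2S)-oxiran-2-yl]ethan-1-ol
Product: 16 1-[(2S)-oxiran-2-yl]ethan-1-one
Conditions: Dess–Martin periodinane, CH2Cl2, 0 °C → rt
Reagents that add atoms: none
Why: Dess–Martin oxidation converts the carbinol into the methyl ketone under non-basic conditions that neither open the oxirane nor enolise its α-carbon, and the volatile ketone is used as a solution.

Step 12
Reactants: 13 (3R,4S)-1-bromo-4,8-dimethyl-3,4-bis(TESO)non-7-ene; 16 1-[(2S)-oxiran-2-yl]ethan-1-one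
Product: 18 (2S,5R,6S)-6,10-dimethyl-2-[(2S)-oxiran-2-yl]-5,6-bis(TESO)undec-9-en-2-ol, via Grignard reagent 17 (not isolated)
Conditions: 13, Mg turnings, Et2O, 35 °C; then 16, Et2O/CH2Cl2, −78 °C; then aq. NH4Cl, −78 °C
Reagents that add atoms: none
Why: Grignard addition to an α,β-epoxy ketone under Cram chelate control: magnesium bridges the carbonyl and oxirane oxygens and the alkyl group adds to the face syn to the oxirane C–H and anti to its CH2, which should set the new tertiary carbinol (C2') as (S) next to the (S)-oxirane carbon, and the ketone reacts much faster than the oxirane at −78 °C.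

Step 13
Reactants: 18 (2S,5R,6S)-6,10-dimethyl-2-[(2S)-oxiran-2-yl]-5,6-bis(TESO)undec-9-en-2-ol
Product: 19 (2S)-2-[(2S,5R,6S)-6,10-dimethyl-2,5,6-tris(TESO)undec-9-en-2-yl]oxirane
Conditions: TESOTf, 2,6-lutidine, CH2Cl2, −78 °C
Reagents that add atoms: triethylsilyl trifluoromethanesulfonate, CC[Si](CC)(CC)OS(=O)(=O)C(F)(F)F
Why: Silylation with the triflate and 2,6-lutidine caps the tertiary alcohol without base-induced Payne rearrangement, which would otherwise scramble the oxirane in the next step.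

Step 14
Reactants: 19 (2S)-2-[(2S,5R,6S)-6,10-dimethyl-2,5,6-tris(TESO)undec-9-en-2-yl]oxirane
Product: 21 [(3S,4S,7R,8S)-3-hydroxy-4,8,12-trimethyl-4,7,8-tris(TESO)tridec-11-en-1-yl]triphenylphosphonium bromide, via betaine 20 (not isolated)
Conditions: Ph3PCH3Br, n-BuLi, THF, 0 °C; then 19, 0 → 45 °C; then aq. NH4Br
Reagents that add atoms: methyltriphenylphosphonium bromide, C[P+](c1ccccc1)(c1ccccc1)c1ccccc1.[Br-]; ammonium bromide, [NH4+].[Br-]
Why: The ylide opens the monosubstituted oxirane at its CH2 terminus (SN2) to a γ-oxido phosphonium betaine, a known reaction of methylenetriphenylphosphorane with epoxides, and protonation gives the hydroxyalkyl phosphonium salt with the C–O bond at the stereocentre untouched.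

Step 15
Reactants: 21 [(3S,4S,7R,8S)-3-hydroxy-4,8,12-trimethyl-4,7,8-tris(TESO)tridec-11-en-1-yl]triphenylphosphonium bromide; 5 (4R)-4-(TBSO)-5-methoxy-5-oxopentanoic acid
Product: 23 [(3S,4S,7R,8S)-3-{[(4R)-4-(TBSO)-5-methoxy-5-oxopentanoyl]oxy}-4,8,12-trimethyl-4,7,8-tris(TESO)tridec-11-en-1-yl]triphenylphosphonium bromide, via mixed anhydride 22 (not isolated)
Conditions: 5, 2,4,6-trichlorobenzoyl chloride, Et3N, toluene, rt; then 21, DMAP, toluene/CH2Cl2, 40 °C
Reagents that add atoms: none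
Why: Yamaguchi esterification through the mixed anhydride acylates the hindered secondary hydroxyl with the distal carboxyl of 5, which places the future ring oxygen O1 on the future C7a, with retention at the carbinol because its C–O bond is not broken.

Step 16
Reactants: 23 [(3S,4S,7R,8S)-3-{[(4R)-4-(TBSO)-5-methoxy-5-oxopentanoyl]oxy}-4,8,12-trimethyl-4,7,8-tris(TESO)tridec-11-en-1-yl]triphenylphosphonium bromide
Product: 25 methyl (2R)-2-(TBSO)-4-{(5S)-5-[(2S,5R,6S)-6,10-dimethyl-2,5,6-tris(TESO)undec-9-en-2-yl]-4,5-dihydrofuran-2-yl}butanoate, via ylide 24 (not isolated)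
Conditions: KN(SiMe3)2 (1.05 equiv), THF/toluene, −78 → 0 °C, then 80 °C
Reagents that add atoms: none
Why: Deprotonation of the phosphonium salt gives the non-stabilised ylide 24, whose carbanionic carbon C3a adds to the carbonyl carbon C7a of the neighbouring ester, and the adduct loses Ph3P=O, so that the C3a=C7a double bond and the dihydrofuran ring (O1, C2, C3, C3a, C7a) arise together. The closest known reaction type is the intramolecular Wittig olefination of ester carbonyls by ω-acyloxyalkylidene phosphoranes, which delivers cyclic enol ethers such as 4,5-dihydrofurans and benzofurans. The ring closes in a 5-exo-trig mode, by attack of C3a on the exocyclic C=O of the ester. No stereocentre is formed: C2 keeps its configuration because the C2–O1 bond is never broken, and C5 is shielded from epimerisation by the use of a single equivalent of base. The step needs chemoselectivity for the O1 ester over the remote methyl ester, which the ring size secures (five-membered against nine-membered cyclic transition state), and it fixes the regiochemistry of the later vinylogous ester because O1 is already bonded to C7a.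

Step 17
Reactants: 25 methyl (2R)-2-(TBSO)-4-{(5S)-5-[(2S,5R,6S)-6,10-dimethyl-2,5,6-tris(TESO)undec-9-en-2-yl]-4,5-dihydrofuran-2-yl}butanoate
Product: 26 potassium (2R)-2-(TBSO)-4-{(5S)-5-[(2S,5R,6S)-6,10-dimethyl-2,5,6-tris(TESO)undec-9-en-2-yl]-4,5-dihydrofuran-2-yl}butanoate
Conditions: KOSiMe3, THF, rt
Reagents that add atoms: potassium trimethylsilanolate, C[Si](C)(C)[O-].[K+]
Why: Potassium trimethylsilanolate cleaves the methyl ester under anhydrous, non-acidic conditions to the potassium carboxylate, which spares the acid-labile enol ether, the silyl ethers and the α-stereocentre.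

Step 18
Reactants: 26 potassium (2R)-2-(TBSO)-4-{(5S)-5-[(2S,5R,6S)-6,10-dimethyl-2,5,6-tris(TESO)undec-9-en-2-yl]-4,5-dihydrofuran-2-yl}butanoate
Product: 28 (2S,5R)-5-(TBSO)-2-[(2S,5R,6S)-6,10-dimethyl-2,5,6-tris(TESO)undec-9-en-2-yl]-3,5,6,7-tetrahydro-1-benzofuran-4(2H)-one, via mixed anhydride 27 (not isolated)
Conditions: (CF3CO)2O (1.0 equiv), 2,6-di-tert-butyl-4-methylpyridine, CH2Cl2, −78 → 0 °C
Reagents that add atoms: none
Why: The carboxylate and trifluoroacetic anhydride give the mixed anhydride, whose α-silyloxyacyl carbon C4 is attacked by the nucleophilic β-carbon C3a of the cyclic enol ether in a 6-(enolendo)-exo-trig closure (C-acylation of an enol ether, as in the acylation of vinyl ethers by anhydrides), and loss of the C3a proton to the hindered pyridine gives the vinylogous ester with O1 on C7a and the ketone on C4 by construction.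

Step 19
Reactants: 28 (2S,5R)-5-(TBSO)-2-[(2S,5R,6S)-6,10-dimethyl-2,5,6-tris(TESO)undec-9-en-2-yl]-3,5,6,7-tetrahydro-1-benzofuran-4(2H)-one
Product: 29 (2S,5R)-5-hydroxy-2-[(2S,5R,6S)-2,5,6-trihydroxy-6,10-dimethylundec-9-en-2-yl]-3,5,6,7-tetrahydro-1-benzofuran-4(2H)-one
Conditions: HF·pyridine, pyridine, THF, 0 °C → rt
Reagents that add atoms: none
Why: Fluoride-mediated desilylation buffered by pyridine removes the TBS group and the three TES groups without aqueous acid or base, so the vinylogous ester, the α-hydroxy ketone and the trisubstituted alkene should survive.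

**Compound list**

1 | D-glutamic acid 5-benzyl ester, (2R)-2-amino-5-(benzyloxy)-5-oxopentanoic acid | OC(=O)[C@@H](CCC(=O)OCc1ccccc1)N | starting material
2 | (2R)-5-(benzyloxy)-2-hydroxy-5-oxopentanoic acid | OC(=O)[C@@H](CCC(=O)OCc1ccccc1)O | intermediate
3 | 5-benzyl 1-methyl (2R)-2-hydroxypentanedioate | COC(=O)[C@@H](CCC(=O)OCc1ccccc1)O | intermediate
4 | 5-benzyl 1-methyl (2R)-2-(TBSO)pentanedioate | COC(=O)[C@@H](CCC(=O)OCc1ccccc1)O[Si](C)(C)C(C)(C)C | intermediate
5 | (4R)-4-(TBSO)-5-methoxy-5-oxopentanoic acid | COC(=O)[C@@H](CCC(=O)O)O[Si](C)(C)C(C)(C)C | intermediate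
6 | (3R)-3-hydroxyoxolan-2-one, (R)-α-hydroxy-γ-butyrolactone | O=C1OCC[C@H]1O | starting material
7 | 5-bromo-2-methylpent-2-ene | BrCCC=C(C)C | starting material
8 | (4-methylpent-3-en-1-yl)lithium | [Li]CCC=C(C)C | intermediate
9 | (3R)-2-(4-methylpent-3-en-1-yl)oxolane-2,3-diol (lactol, both C2 epimers) | CC(C)=CCCC1(O)OCC[C@H]1O | intermediate
10 | (3R,4S)-4,8-dimethylnon-7-ene-1,3,4-triol | OCC[C@@H](O)[C@@](C)(O)CCC=C(C)C | intermediate
11 | (3R,4S)-4,8-dimethyl-1,3,4-tris(TESO)non-7-ene | CC[Si](CC)(CC)OCC[C@@H](O[Si](CC)(CC)CC)[C@@](C)(O[Si](CC)(CC)CC)CCC=C(C)C | intermediate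
12 | (3R,4S)-4,8-dimethyl-3,4-bis(TESO)non-7-en-1-ol | OCC[C@@H](O[Si](CC)(CC)CC)[C@@](C)(O[Si](CC)(CC)CC)CCC=C(C)C | intermediate
13 | (3R,4S)-1-bromo-4,8-dimethyl-3,4-bis(TESO)non-7-ene | BrCC[C@@H](O[Si](CC)(CC)CC)[C@@](C)(O[Si](CC)(CC)CC)CCC=C(C)C | intermediate
14 | rac-but-3-en-2-ol | CC(O)C=C | starting material
15 | (1R)-1-[(2S)-oxiran-2-yl]ethan-1-ol | C[C@@H](O)[C@@H]1CO1 | intermediate
16 | 1-[(2S)-oxiran-2-yl]ethan-1-one | CC(=O)[C@@H]1CO1 | intermediate
17 | [(3R,4S)-4,8-dimethyl-3,4-bis(TESO)non-7-en-1-yl]magnesium bromide | Br[Mg]CC[C@@H](O[Si](CC)(CC)CC)[C@@](C)(O[Si](CC)(CC)CC)CCC=C(C)C | intermediate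
18 | (2S,5R,6S)-6,10-dimethyl-2-[(2S)-oxiran-2-yl]-5,6-bis(TESO)undec-9-en-2-ol | C1O[C@@H]1[C@@](C)(O)CC[C@@H](O[Si](CC)(CC)CC)[C@@](C)(O[Si](CC)(CC)CC)CCC=C(C)C | intermediate
19 | (2S)-2-[(2S,5R,6S)-6,10-dimethyl-2,5,6-tris(TESO)undec-9-en-2-yl]oxirane | C1O[C@@H]1[C@@](C)(O[Si](CC)(CC)CC)CC[C@@H](O[Si](CC)(CC)CC)[C@@](C)(O[Si](CC)(CC)CC)CCC=C(C)C | intermediate
20 | (3S,4S,7R,8S)-4,8,12-trimethyl-4,7,8-tris(TESO)-1-(triphenylphosphonio)tridec-11-en-3-olate (betaine) | [O-][C@@H](CC[P+](c1ccccc1)(c1ccccc1)c1ccccc1)[C@@](C)(O[Si](CC)(CC)CC)CC[C@@H](O[Si](CC)(CC)CC)[C@@](C)(O[Si](CC)(CC)CC)CCC=C(C)C | intermediate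
21 | [(3S,4S,7R,8S)-3-hydroxy-4,8,12-trimethyl-4,7,8-tris(TESO)tridec-11-en-1-yl]triphenylphosphonium bromide | [Br-].O[C@@H](CC[P+](c1ccccc1)(c1ccccc1)c1ccccc1)[C@@](C)(O[Si](CC)(CC)CC)CC[C@@H](O[Si](CC)(CC)CC)[C@@](C)(O[Si](CC)(CC)CC)CCC=C(C)C | intermediate
22 | (4R)-4-(TBSO)-5-methoxy-5-oxopentanoic 2,4,6-trichlorobenzoic anhydride | COC(=O)[C@@H](CCC(=O)OC(=O)c1c(Cl)cc(Cl)cc1Cl)O[Si](C)(C)C(C)(C)C | intermediate
23 | [(3S,4S,7R,8S)-3-{[(4R)-4-(TBSO)-5-methoxy-5-oxopentanoyl]oxy}-4,8,12-trimethyl-4,7,8-tris(TESO)tridec-11-en-1-yl]triphenylphosphonium bromide | [Br-].COC(=O)[C@@H](CCC(=O)O[C@@H](CC[P+](c1ccccc1)(c1ccccc1)c1ccccc1)[C@@](C)(O[Si](CC)(CC)CC)CC[C@@H](O[Si](CC)(CC)CC)[C@@](C)(O[Si](CC)(CC)CC)CCC=C(C)C)O[Si](C)(C)C(C)(C)C | intermediate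
24 | methyl (2R)-2-(TBSO)-5-oxo-5-{[(3S,4S,7R,8S)-4,8,12-trimethyl-4,7,8-tris(TESO)-1-(triphenyl-λ5-phosphanylidene)tridec-11-en-3-yl]oxy}pentanoate (ylide) | COC(=O)[C@@H](CCC(=O)O[C@@H](CC=P(c1ccccc1)(c1ccccc1)c1ccccc1)[C@@](C)(O[Si](CC)(CC)CC)CC[C@@H](O[Si](CC)(CC)CC)[C@@](C)(O[Si](CC)(CC)CC)CCC=C(C)C)O[Si](C)(C)C(C)(C)C | intermediate
25 | methyl (2R)-2-(TBSO)-4-{(5S)-5-[(2S,5R,6S)-6,10-dimethyl-2,5,6-tris(TESO)undec-9-en-2-yl]-4,5-dihydrofuran-2-yl}butanoate | COC(=O)[C@@H](CCC1=CC[C@H](O1)[C@@](C)(O[Si](CC)(CC)CC)CC[C@@H](O[Si](CC)(CC)CC)[C@@](C)(O[Si](CC)(CC)CC)CCC=C(C)C)O[Si](C)(C)C(C)(C)C | intermediate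
26 | potassium (2R)-2-(TBSO)-4-{(5S)-5-[(2S,5R,6S)-6,10-dimethyl-2,5,6-tris(TESO)undec-9-en-2-yl]-4,5-dihydrofuran-2-yl}butanoate | [K+].[O-]C(=O)[C@@H](CCC1=CC[C@H](O1)[C@@](C)(O[Si](CC)(CC)CC)CC[C@@H](O[Si](CC)(CC)CC)[C@@](C)(O[Si](CC)(CC)CC)CCC=C(C)C)O[Si](C)(C)C(C)(C)C | intermediate
27 | (2R)-2-(TBSO)-4-{(5S)-5-[(2S,5R,6S)-6,10-dimethyl-2,5,6-tris(TESO)undec-9-en-2-yl]-4,5-dihydrofuran-2-yl}butanoic trifluoroacetic anhydride | FC(F)(F)C(=O)OC(=O)[C@@H](CCC1=CC[C@H](O1)[C@@](C)(O[Si](CC)(CC)CC)CC[C@@H](O[Si](CC)(CC)CC)[C@@](C)(O[Si](CC)(CC)CC)CCC=C(C)C)O[Si](C)(C)C(C)(C)C | intermediate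
28 | (2S,5R)-5-(TBSO)-2-[(2S,5R,6S)-6,10-dimethyl-2,5,6-tris(TESO)undec-9-en-2-yl]-3,5,6,7-tetrahydro-1-benzofuran-4(2H)-one | CC(C)=CCC[C@](C)(O[Si](CC)(CC)CC)[C@H](O[Si](CC)(CC)CC)CC[C@](C)(O[Si](CC)(CC)CC)[C@@H]1CC2=C(CC[C@@H](O[Si](C)(C)C(C)(C)C)C2=O)O1 | intermediate
29 | (2S,5R)-5-hydroxy-2-[(2S,5R,6S)-2,5,6-trihydroxy-6,10-dimethylundec-9-en-2-yl]-3,5,6,7-tetrahydro-1-benzofuran-4(2H)-one | CC(C)=CCC[C@](C)(O)[C@H](O)CC[C@](C)(O)[C@@H]1CC2=C(CC[C@@H](O)C2=O)O1 | target

**Totals**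

Total step count: 19.
Longest linear sequence: 13 steps (steps 5–9, then steps 12–19).

**Steps most likely to fail**

Step 16 (key ring closure). The ylide may be quenched by proton transfer from the α-positions of the esters, or the tetrahedral adduct may collapse by acyl migration from O1 to C3a without loss of Ph3P=O, so that the enol ether does not form cleanly. The fallback sets out from oxirane 19 and acid 5, returns at 25, and builds the same enol ether by cross-coupling instead of olefination. Oxirane 19 is opened at its CH2 terminus by dilithium acetate (AcOH, LiN(iPr)2, THF, 45 °C) to the hydroxy acid (4S,5S,8R,9S)-4-hydroxy-5,9,13-trimethyl-5,8,9-tris(TESO)tetradec-12-enoic acid F1. This closes on buffered work-up to the γ-lactone (5S)-5-[(2S,5R,6S)-6,10-dimethyl-2,5,6-tris(TESO)undec-9-en-2-yl]oxolan-2-one F2. KN(SiMe3)2 and ClP(O)(OPh)2 (THF, −78 °C) convert it into the ketene acetal phosphate (5S)-5-[(2S,5R,6S)-6,10-dimethyl-2,5,6-tris(TESO)undec-9-en-2-yl]-4,5-dihydrofuran-2-yl diphenyl phosphate F3. In parallel, acid 5 is iododecarboxylated (PhI(OAc)2, I2, hν) to methyl (2R)-2-(TBSO)-4-iodobutanoate F4, and zinc dust (THF) gives [(3R)-3-(TBSO)-4-methoxy-4-oxobutyl]zinc iodide F5. Negishi coupling of F3 with F5 (Pd(PPh3)4, THF, 50 °C) forms the C7–C7a bond and should give 25.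

Step 18 (six-membered ring closure). The acid-labile enol ether may be protonated or oligomerised, or the trifluoroacetyl group may be transferred instead of the α-silyloxyacyl group, before C3a reaches C4. The fallback sets out from ester 25, returns at 28, and closes the ring at the aldehyde oxidation level. i-Bu2AlH (CH2Cl2, −78 °C) reduces 25 to (2R)-2-(TBSO)-4-{(5S)-5-[(2S,5R,6S)-6,10-dimethyl-2,5,6-tris(TESO)undec-9-en-2-yl]-4,5-dihydrofuran-2-yl}butanal F6. Me2AlCl (CH2Cl2, −78 °C) then promotes a carbonyl-ene (Prins-type) closure of the C3a–C4 bond to (2S,5R)-5-(TBSO)-2-[(2S,5R,6S)-6,10-dimethyl-2,5,6-tris(TESO)undec-9-en-2-yl]-2,3,4,5,6,7-hexahydro-1-benzofuran-4-ol F7 (both C4 epimers). MnO2 (CH2Cl2, rt) oxidises the allylic alcohol to 28.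

Step 14 (oxirane opening by the ylide). The oxirane next to the quaternary silyloxy carbon may open sluggishly, so that the basic ylide decomposes or attacks a silyl ether first. The fallback sets out from oxirane 19, returns at 21, and brings in C3a as a hydroxymethyl anion equivalent. i-PrO(Me)2SiCH2MgCl with CuI (catalytic; THF, 0 °C) opens 19 to (3S,4S,7R,8S)-1-[dimethyl(propan-2-yloxy)silyl]-4,8,12-trimethyl-4,7,8-tris(TESO)tridec-11-en-3-ol F8. Tamao–Fleming oxidation (H2O2, KF, KHCO3, THF/MeOH) gives (3S,4S,7R,8S)-4,8,12-trimethyl-4,7,8-tris(TESO)tridec-11-ene-1,3-diol F9. Appel bromination of the primary hydroxyl (CBr4, PPh3, 0 °C) gives (3S,4S,7R,8S)-1-bromo-4,8,12-trimethyl-4,7,8-tris(TESO)tridec-11-en-3-ol F10, and PPh3 (MeCN, 80 °C) quaternises it to 21.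

**Further compounds**

F1 | step 16 | (4S,5S,8R,9S)-4-hydroxy-5,9,13-trimethyl-5,8,9-tris(TESO)tetradec-12-enoic acid | OC(=O)CC[C@H](O)[C@@](C)(O[Si](CC)(CC)CC)CC[C@@H](O[Si](CC)(CC)CC)[C@@](C)(O[Si](CC)(CC)CC)CCC=C(C)C
F2 | step 16 | (5S)-5-[(2S,5R,6S)-6,10-dimethyl-2,5,6-tris(TESO)undec-9-en-2-yl]oxolan-2-one | O=C1CC[C@H](O1)[C@@](C)(O[Si](CC)(CC)CC)CC[C@@H](O[Si](CC)(CC)CC)[C@@](C)(O[Si](CC)(CC)CC)CCC=C(C)C
F3 | step 16 | (5S)-5-[(2S,5R,6S)-6,10-dimethyl-2,5,6-tris(TESO)undec-9-en-2-yl]-4,5-dihydrofuran-2-yl diphenyl phosphate | O=P(Oc1ccccc1)(Oc1ccccc1)OC1=CC[C@H](O1)[C@@](C)(O[Si](CC)(CC)CC)CC[C@@H](O[Si](CC)(CC)CC)[C@@](C)(O[Si](CC)(CC)CC)CCC=C(C)C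
F4 | step 16 | methyl (2R)-2-(TBSO)-4-iodobutanoate | COC(=O)[C@@H](CCI)O[Si](C)(C)C(C)(C)C
F5 | step 16 | [(3R)-3-(TBSO)-4-methoxy-4-oxobutyl]zinc iodide | COC(=O)[C@@H](CC[Zn]I)O[Si](C)(C)C(C)(C)C
F6 | step 18 | (2R)-2-(TBSO)-4-{(5S)-5-[(2S,5R,6S)-6,10-dimethyl-2,5,6-tris(TESO)undec-9-en-2-yl]-4,5-dihydrofuran-2-yl}butanal | O=C[C@@H](CCC1=CC[C@H](O1)[C@@](C)(O[Si](CC)(CC)CC)CC[C@@H](O[Si](CC)(CC)CC)[C@@](C)(O[Si](CC)(CC)CC)CCC=C(C)C)O[Si](C)(C)C(C)(C)C
F7 | step 18 | (2S,5R)-5-(TBSO)-2-[(2S,5R,6S)-6,10-dimethyl-2,5,6-tris(TESO)undec-9-en-2-yl]-2,3,4,5,6,7-hexahydro-1-benzofuran-4-ol (both C4 epimers) | CC(C)=CCC[C@](C)(O[Si](CC)(CC)CC)[C@H](O[Si](CC)(CC)CC)CC[C@](C)(O[Si](CC)(CC)CC)[C@@H]1CC2=C(CC[C@@H](O[Si](C)(C)C(C)(C)C)C2O)O1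
F8 | step 14 | (3S,4S,7R,8S)-1-[dimethyl(propan-2-yloxy)silyl]-4,8,12-trimethyl-4,7,8-tris(TESO)tridec-11-en-3-ol | CC(C)O[Si](C)(C)CC[C@H](O)[C@@](C)(O[Si](CC)(CC)CC)CC[C@@H](O[Si](CC)(CC)CC)[C@@](C)(O[Si](CC)(CC)CC)CCC=C(C)C
F9 | step 14 | (3S,4S,7R,8S)-4,8,12-trimethyl-4,7,8-tris(TESO)tridec-11-ene-1,3-diol | OCC[C@H](O)[C@@](C)(O[Si](CC)(CC)CC)CC[C@@H](O[Si](CC)(CC)CC)[C@@](C)(O[Si](CC)(CC)CC)CCC=C(C)C
F10 | step 14 | (3S,4S,7R,8S)-1-bromo-4,8,12-trimethyl-4,7,8-tris(TESO)tridec-11-en-3-ol | BrCC[C@H](O)[C@@](C)(O[Si](CC)(CC)CC)CC[C@@H](O[Si](CC)(CC)CC)[C@@](C)(O[Si](CC)(CC)CC)CCC=C(C)C
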